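## The problem

The target 24, 2-(2,5-dihydroxy-4-methoxyphenyl)-5,7-dihydroxy-6,8-dimethoxy-4H-chromen-4-one, is a flavone in which benzene ring A is fused through C4a–C8a to pyranone ring C, and ring C carries aryl ring B at C2. There is no stereocentre, so the whole difficulty is positional. Ring A is fully substituted, with oxygen on every carbon from C5 to C8 in alternating form (5-OH, 6-OMe, 7-OH, 8-OMe), and ring B is a 1,2,4-trioxygenated arene with free 2'- and 5'-hydroxyls and a 4'-methyl ether, so seven oxygen atoms have to be told apart. The free phenols are the delicate part, because the hydroquinone of ring B and the polyphenolic ring A are easily oxidised to quinones under basic, aerobic conditions; they should stay masked until the last step and be released without oxidants. The feature that opens the key step is that C8a and C4a are adjacent ring-A carbons bearing O1 and the C4 acyl carbon, the two ends of a carboxylic acid C–O bond, so the C4a–C8a edge can be introduced as an aryne. The four oxygenated carbons flanking that edge fall into two pairs (C5/C8 and C6/C7), so the aryne can be made mirror-symmetric. The pairs can be told apart afterwards through their relation to the C4 carbonyl, since C5–O is peri to it and C7–O is para to it.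

## Retrosynthesis

**24 from 23.** The last cut removes four O–C bonds: the 5-O-methyl, the 7-O-benzyl and the two methoxymethyl groups on ring B of 23. Doing this last keeps the hydroquinone and the 5,7-diol masked through every basic step. One Lewis acid can do all four, and the forward reaction must cleave only the methyl ether that is peri to the C4 carbonyl and leave the 6-, 8- and 4'-methyl ethers.

**23 from 20 through 21 and 22.** The 6-OMe/7-OBn pattern of 23 is traced to the symmetric 6,7-bis(benzyloxy) flavone 20. Hydrogenolysis gives diol 21, the more acidic 7-OH (para to the C4 carbonyl) is re-benzylated to 22, and the 6-OH is methylated. Carrying two different groups at C6 and C7 through the ring construction would make the aryne unsymmetric and give two regioisomers, so three short adjustment steps are the price of a regiochemically silent key step. The forward sequence asks only that the two hydroxyls of 21 differ enough in acidity.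

**20 from 12 and 17.** Three bonds are cut at once: O1–C8a, C4a–C4 and O1–C2. This turns 20 into arylpropiolic acid 17 and benzyne 18, which is released from silyl triflate 12. A classical flavone construction would start from a preformed ring-A phenol and would need a regioselective C-acylation of a pentaoxygenated benzene. The aryne cut removes that question, because 18 is symmetric (OMe at the future C5 and C8, OBn at C6 and C7). The precursors are two separate benzene derivatives. The forward reaction must transfer the acyl group to carbon, giving phenoxide 19, and then close ring C in the 6-endo mode.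

**17 from 13.** The C1'–alkyne bond of 17 is cut to aryl iodide 15 and propiolic acid 16. The iodide comes from bis-MOM ether 14 by iodination at the position para to the methoxy group, and 14 from methoxyhydroquinone 13. The substitution pattern of ring B is already present in 13, so nothing has to be differentiated.

**12 from 8.** The C–Si and O–S bonds of 12 are cut back to o-bromophenol 8: O-silylation to 9, bromine–lithium exchange to 10, silyl migration to phenoxide 11 and triflation. This is the standard entry to o-silylaryl triflates and needs only an ortho relationship of OH and Br.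

**8 from 1.** The phenol oxygen of 8 is introduced next to the bromine of 5 by deprotonation of the one remaining ring hydrogen to aryllithium 6, borylation to borate 7 and oxidation. Bromide 5 comes from the symmetric tetraether 4, in which the two ring hydrogens are equivalent. Ether 4 is the dibenzyl ether of catechol 3, which arises from 2,5-dimethoxyphenol 1 by ortho-formylation to aldehyde 2 and Dakin oxidation. Each step acts on the only available position, so no isomers are expected anywhere in this branch.

## Roads not taken

Alternative 1: The cut goes through ring A itself, at C5–C6 and C8–C8a. 1,3-Dimethoxyacetone A1 and dimethyl malonate A2 would be joined by a double Claisen condensation under NaOMe, and enolisation of the ring so formed would give 2,4-dimethoxybenzene-1,3,5-triol A3.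
- Merits: A3 carries the 6,8-dimethoxy-5,7-dihydroxy pattern in its final form and is assembled from the two acyclic three-carbon units A1 and A2. A3 is symmetric about its one free carbon (the future C4a), so acylation there and closure through either neighbouring hydroxyl lead to the same flavone. No oxygen on ring A ever has to be exchanged.
- Where it is better: the chosen plan spends four steps after the coupling on the 6/7 exchange and the 5-O-demethylation; this road needs none of them.
- Weak points: A2 is deprotonated at its own methylene first, which makes its esters poor acceptors. A1 can condense with itself. A3 is an electron-rich, air-sensitive phenol that must be C-acylated selectively before ring C and ring B are added by a separate multistep flavone synthesis.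
- What the chosen plan sets against it: a known reaction type on aromatic partners, attachment of ring B and closure of ring C in one operation, and protected phenols until the end.

Alternative 2: The cut is at C4a–C5 and O1–C2 of a polyketide-like precursor, 6-{4-[2,5-bis(benzyloxy)-4-methoxyphenyl]-2-oxobut-3-yn-1-yl}-4-hydroxy-3,5-dimethoxy-2H-pyran-2-one A4. Mg(OMe)2 would open the lactone, the doubly activated methylene (C4a) would attack the liberated ester carbonyl (C5) to form ring A, and one of the two equivalent phenoxides would add to the ynone to give 2-[2,5-bis(benzyloxy)-4-methoxyphenyl]-5,7-dihydroxy-6,8-dimethoxychromen-4-one A5.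
- Merits: A5 has ring A in final form, the symmetry of the new phloroglucinol removes any regiochemical question, and a single hydrogenolysis of A5 would lead to 24.
- Where it is better: the endgame is one step against four in the chosen plan.
- Weak points: A4 is a masked tetracarbonyl chain whose ynone is exposed to methoxide. The preparation of A4 (a 3,5-dimethoxylated hydroxypyranone with a C6 side chain that must then be acylated by an arylpropiolyl unit) is long and has little precedent. The 6-endo versus 5-exo question at the ynone is the same as in the chosen plan.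
- What the chosen plan sets against it: both precursors are reached by ordinary aromatic substitution chemistry, and the risk is concentrated in one step with a documented reaction type.

Alternative 3: The cut is in ring B, at C1'–C2' and C5'–C6'. The diene 4-methoxy-2-(trimethylsilyloxy)furan A6 would add across the terminal alkyne of 5,7-bis(benzyloxy)-2-ethynyl-6,8-dimethoxychromen-4-one A7. Opening of the oxygen bridge at the silyloxy-bearing bridgehead and tautomerisation would then give 5,7-bis(benzyloxy)-2-(2,5-dihydroxy-4-methoxyphenyl)-6,8-dimethoxychromen-4-one A8.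
- Merits: in A8 ring B would appear with both hydroxyls free and the methoxy group in place. The polarisation of the two partners is matched, the nucleophilic C5 of A6 meeting the electrophilic alkyne terminus of A7.
- Where it is better: ring B needs no protecting groups, and A8 would need only one hydrogenolysis to reach 24. The chosen plan installs two MOM groups and needs four steps after its key step.
- Weak points: it builds the easy ring and leaves the hard one. A7 already contains the fully differentiated ring A and ring C, so the main problem is only moved into the preparation of A7. A6, like other silyloxyfurans, often reacts with such acceptors by stepwise vinylogous Michael addition instead of cycloaddition. The C2=C3 bond of the chromone in A7 is a competing acceptor.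
- What the chosen plan sets against it: its key step makes the difficult junction of ring A and ring C itself.

Key step: step 10

Remark: 24 is treated as the neutral tetraphenol without stereocentres; 1, 13 and 16 are taken to be purchasable.

## Route

Step 1
Reactants: 1 2,5-dimethoxyphenol
Product: 2 2-hydroxy-3,6-dimethoxybenzaldehyde
Conditions: MgCl2 (1.5 equiv), Et3N (3.8 equiv), (CH2O)n (excess), MeCN, reflux; aq. HCl work-up
Reagents that add atoms: paraformaldehyde (as formaldehyde) C=O
Why: MgCl2/Et3N-mediated ortho-formylation of phenols: the magnesium phenoxide delivers formaldehyde through a chelate to the only free ortho carbon, and a second formaldehyde oxidises the benzylic alkoxide to the aldehyde.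

Step 2
Reactants: 2 2-hydroxy-3,6-dimethoxybenzaldehyde
Product: 3 3,6-dimethoxybenzene-1,2-diol
Conditions: 30% H2O2, aq. NaOH, THF, 0 °C to rt, N2; then aq. HCl, Na2S2O3 wash
Reagents that add atoms: hydrogen peroxide OO
Why: Dakin oxidation: the hydroperoxide adduct of the electron-rich o-hydroxybenzaldehyde undergoes aryl migration to the formate, which is saponified in the same flask; the conversion of o-vanillin to 3-methoxycatechol is the close model.

Step 3
Reactants: 3 3,6-dimethoxybenzene-1,2-diol
Product: 4 2,3-bis(benzyloxy)-1,4-dimethoxybenzene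
Conditions: BnBr (2.4 equiv), K2CO3 (3 equiv), DMF, 60 °C, N2
Reagents that add atoms: benzyl bromide BrCc1ccccc1
Why: Williamson etherification of both catechol hydroxyls; air is excluded because the catechol anion is oxidation-prone.

Step 4
Reactants: 4 2,3-bis(benzyloxy)-1,4-dimethoxybenzene
Product: 5 2,3-bis(benzyloxy)-5-bromo-1,4-dimethoxybenzene
Conditions: NBS (1.0 equiv), MeCN, 0 °C to rt, dark
Reagents that add atoms: N-bromosuccinimide O=C1CCC(=O)N1Br
Why: Electrophilic aromatic bromination; the two ring hydrogens of 4 are equivalent, so one equivalent of NBS can give only one monobromide, and the bromine slows a second substitution.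

Step 5
Reactants: 5 2,3-bis(benzyloxy)-5-bromo-1,4-dimethoxybenzene
Product: 8 3,4-bis(benzyloxy)-6-bromo-2,5-dimethoxyphenol, via aryllithium 6 (not isolated), via lithium aryltriisopropoxyborate 7 (not isolated)
Conditions: B(OiPr)3 (1.5 equiv) present, LiN(iPr)2 (1.2 equiv) added, THF, −78 °C to 0 °C; then AcOH, 30% H2O2, 0 °C to rt
Reagents that add atoms: hydrogen peroxide OO
Why: Directed ortho-lithiation at the hydrogen flanked by Br and OMe (as with 3-bromoanisole), in-situ borylation and peroxide oxidation of the C–B bond; the borate traps 6 before loss of LiBr or bromine scrambling, and the amide base should leave the benzyl ethers untouched at −78 °C.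

Step 6
Reactants: 8 3,4-bis(benzyloxy)-6-bromo-2,5-dimethoxyphenol
Product: 12 3,4-bis(benzyloxy)-2,5-dimethoxy-6-(trimethylsilyl)phenyl trifluoromethanesulfonate, via aryl trimethylsilyl ether 9 (not isolated), via aryllithium 10 (not isolated), via lithium silylphenoxide 11 (not isolated)
Conditions: HN(SiMe3)2, THF, 70 °C, then evaporation; n-BuLi (1.1 equiv), THF, −100 °C to −78 °C; Tf2O (1.2 equiv), −100 °C to rt
Reagents that add atoms: hexamethyldisilazane C[Si](C)(C)N[Si](C)(C)C; trifluoromethanesulfonic anhydride O=S(=O)(OS(=O)(=O)C(F)(F)F)C(F)(F)F
Why: Standard o-silylaryl triflate synthesis: O-silylation, bromine–lithium exchange, 1,3 O-to-C silyl shift (retro-Brook rearrangement) driven by phenoxide formation, then O-triflation; exchange at −100 °C is faster than benzylic deprotonation.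

Step 7
Reactants: 13 methoxyhydroquinone (2-methoxybenzene-1,4-diol)
Product: 14 2-methoxy-1,4-bis(methoxymethoxy)benzene
Conditions: MOMCl (2.6 equiv), iPr2NEt (3.5 equiv), CH2Cl2, 0 °C to rt, N2
Reagents that add atoms: chloromethyl methyl ether COCCl
Why: Double O-alkylation of the hydroquinone; the MOM acetals withstand base, fluoride, palladium catalysis and hydrogenolysis and are cleaved by the final Lewis acid.

Step 8
Reactants: 14 2-methoxy-1,4-bis(methoxymethoxy)benzene
Product: 15 1-iodo-4-methoxy-2,5-bis(methoxymethoxy)benzene
Conditions: NIS (1.05 equiv), MeCN, rt, dark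
Reagents that add atoms: N-iodosuccinimide O=C1CCC(=O)N1I
Why: Electrophilic iodination at the carbon para to OMe and ortho to OMOM, the usual site in 1,2,4-trialkoxybenzenes; the neutral medium spares the acetals.

Step 9
Reactants: 15 1-iodo-4-methoxy-2,5-bis(methoxymethoxy)benzene; 16 propiolic acid
Product: 17 3-[4-methoxy-2,5-bis(methoxymethoxy)phenyl]prop-2-ynoic acid
Conditions: 16 (1.3 equiv), Pd(PPh3)4 (3 mol%), DBU (2.4 equiv), DMSO, 35 °C; then cold aq. citric acid to pH 3
Reagents that add atoms: none
Why: Copper-free Sonogashira-type coupling of an aryl iodide with propiolic acid as its amidinium salt; near room temperature the coupled acid should not decarboxylate, and the mildly acidic work-up frees the acid without touching the MOM groups.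

Step 10
Reactants: 12 3,4-bis(benzyloxy)-2,5-dimethoxy-6-(trimethylsilyl)phenyl trifluoromethanesulfonate; 17 3-[4-methoxy-2,5-bis(methoxymethoxy)phenyl]prop-2-ynoic acid
Product: 20 6,7-bis(benzyloxy)-5,8-dimethoxy-2-[4-methoxy-2,5-bis(methoxymethoxy)phenyl]-4H-chromen-4-one, via tetraalkoxybenzyne 18 (not isolated), via cesium acylphenoxide ynone 19 (not isolated)
Conditions: 12 (1.5 equiv), CsF (4 equiv), THF, 125 °C (sealed tube), 24 h
Reagents that add atoms: none
Why: Fluoride removes the silyl group of 12 and triflate leaves, giving benzyne 18, whose strained bond is attacked by the cesium carboxylate of 17. The aryl anion so formed, ortho to the ester oxygen, adds to the ester carbonyl through a four-membered ring, and its collapse delivers the acyl group to carbon and releases phenoxide 19, a net insertion of the aryne into the acid C–O bond (O1–C8a and C4a–C4). This is the known fluoride-mediated C–O insertion of arynes into carboxylic acids, which with arylpropiolic acids continues to flavones. Phenoxide 19 closes ring C by 6-endo-dig oxa-Michael addition to the ynone β-carbon (O1–C2), and the vinyl anion takes its proton from the bifluoride formed from the acid proton. No stereocentre is formed. Regiochemistry of the aryne addition cannot arise, because 18 has a mirror plane through the midpoints of the C4a–C8a and C6–C7 bonds and both orientations give 20. Acyl transfer must outrun protonation of the aryl anion (which would give the aryl ester), and the high temperature, the excess of 12 and the low concentration of free acid favour it. The 6-endo closure must outrun 5-exo closure to an aurone; attack at the β-carbon gives a carbonyl-stabilised allenolate whereas attack at the α-carbon would give an unstabilised vinyl anion, and the proton donor in the medium favours the conjugate mode.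

Step 11
Reactants: 20 6,7-bis(benzyloxy)-5,8-dimethoxy-2-[4-methoxy-2,5-bis(methoxymethoxy)phenyl]-4H-chromen-4-one
Product: 21 6,7-dihydroxy-5,8-dimethoxy-2-[4-methoxy-2,5-bis(methoxymethoxy)phenyl]-4H-chromen-4-one
Conditions: H2 (1 atm), 10% Pd/C, EtOAc–MeOH, rt
Reagents that add atoms: none
Why: Hydrogenolysis of the two aryl benzyl ethers; MOM and methyl ethers and the pyranone double bond should be inert at 1 atm and room temperature.

Step 12
Reactants: 21 6,7-dihydroxy-5,8-dimethoxy-2-[4-methoxy-2,5-bis(methoxymethoxy)phenyl]-4H-chromen-4-one
Product: 22 7-(benzyloxy)-6-hydroxy-5,8-dimethoxy-2-[4-methoxy-2,5-bis(methoxymethoxy)phenyl]-4H-chromen-4-one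
Conditions: BnBr (1.05 equiv), K2CO3 (1.1 equiv), DMF, 0 °C to rt, Ar
Reagents that add atoms: benzyl bromide BrCc1ccccc1
Why: Williamson benzylation under acidity control: the 7-OH is para to the C4 carbonyl (a vinylogous acid) and should be the only hydroxyl ionised by one equivalent of carbonate, as in the selective 7-O-alkylation of 6,7-dihydroxycoumarins and 6,7-dihydroxyflavones.

Step 13
Reactants: 22 7-(benzyloxy)-6-hydroxy-5,8-dimethoxy-2-[4-methoxy-2,5-bis(methoxymethoxy)phenyl]-4H-chromen-4-one
Product: 23 7-(benzyloxy)-5,6,8-trimethoxy-2-[4-methoxy-2,5-bis(methoxymethoxy)phenyl]-4H-chromen-4-one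
Conditions: MeI (3 equiv), K2CO3 (2 equiv), DMF, rt to 40 °C
Reagents that add atoms: iodomethane CI
Why: Williamson methylation of the one remaining phenol; no other acidic site is present.

Step 14
Reactants: 23 7-(benzyloxy)-5,6,8-trimethoxy-2-[4-methoxy-2,5-bis(methoxymethoxy)phenyl]-4H-chromen-4-one
Product: 24 2-(2,5-dihydroxy-4-methoxyphenyl)-5,7-dihydroxy-6,8-dimethoxy-4H-chromen-4-one
Conditions: BCl3 (excess), C6HMe5 (4 equiv), CH2Cl2, −78 °C to 0 °C, Ar; then MeOH and 1 M aq. HCl, rt
Reagents that add atoms: none
Why: BCl3 chelates between the C4 carbonyl and the 5-OMe oxygen and chloride removes that methyl (peri-selective demethylation), while the same reagent cleaves the benzyl ether (cation trapped by pentamethylbenzene) and both MOM acetals; the 6-, 8- and 4'-methyl ethers lack the chelate and should survive at 0 °C.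

## Compound list

1 | 2,5-dimethoxyphenol | COc1ccc(OC)c(O)c1 | starting material
2 | 2-hydroxy-3,6-dimethoxybenzaldehyde | COc1ccc(OC)c(C=O)c1O | intermediate
3 | 3,6-dimethoxybenzene-1,2-diol | COc1ccc(OC)c(O)c1O | intermediate
4 | 2,3-bis(benzyloxy)-1,4-dimethoxybenzene | COc1ccc(OC)c(OCc2ccccc2)c1OCc1ccccc1 | intermediate
5 | 2,3-bis(benzyloxy)-5-bromo-1,4-dimethoxybenzene | COc1cc(Br)c(OC)c(OCc2ccccc2)c1OCc1ccccc1 | intermediate
6 | [3,4-bis(benzyloxy)-6-bromo-2,5-dimethoxyphenyl]lithium | [Li]c1c(Br)c(OC)c(OCc2ccccc2)c(OCc2ccccc2)c1OC | intermediate
7 | lithium [3,4-bis(benzyloxy)-6-bromo-2,5-dimethoxyphenyl]tris(propan-2-yloxy)borate | [Li+].CC(C)O[B-](OC(C)C)(OC(C)C)c1c(Br)c(OC)c(OCc2ccccc2)c(OCc2ccccc2)c1OC | intermediate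
8 | 3,4-bis(benzyloxy)-6-bromo-2,5-dimethoxyphenol | COc1c(O)c(Br)c(OC)c(OCc2ccccc2)c1OCc1ccccc1 | intermediate
9 | [3,4-bis(benzyloxy)-6-bromo-2,5-dimethoxyphenoxy]trimethylsilane | COc1c(O[Si](C)(C)C)c(Br)c(OC)c(OCc2ccccc2)c1OCc1ccccc1 | intermediate
10 | [4,5-bis(benzyloxy)-3,6-dimethoxy-2-(trimethylsilyloxy)phenyl]lithium | [Li]c1c(O[Si](C)(C)C)c(OC)c(OCc2ccccc2)c(OCc2ccccc2)c1OC | intermediate
11 | lithium 3,4-bis(benzyloxy)-2,5-dimethoxy-6-(trimethylsilyl)phenoxide | [Li+].[O-]c1c(OC)c(OCc2ccccc2)c(OCc2ccccc2)c(OC)c1[Si](C)(C)C | intermediate
12 | 3,4-bis(benzyloxy)-2,5-dimethoxy-6-(trimethylsilyl)phenyl trifluoromethanesulfonate | COc1c(OCc2ccccc2)c(OCc2ccccc2)c(OC)c([Si](C)(C)C)c1OS(=O)(=O)C(F)(F)F | intermediate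
13 | methoxyhydroquinone (2-methoxybenzene-1,4-diol) | COc1cc(O)ccc1O | starting material
14 | 2-methoxy-1,4-bis(methoxymethoxy)benzene | COCOc1ccc(OCOC)c(OC)c1 | intermediate
15 | 1-iodo-4-methoxy-2,5-bis(methoxymethoxy)benzene | COCOc1cc(OC)c(OCOC)cc1I | intermediate
16 | propiolic acid | C#CC(=O)O | starting material
17 | 3-[4-methoxy-2,5-bis(methoxymethoxy)phenyl]prop-2-ynoic acid | OC(=O)C#Cc1cc(OCOC)c(OC)cc1OCOC | intermediate
18 | 4,5-bis(benzyloxy)-3,6-dimethoxybenzyne (1,2-didehydro-4,5-bis(benzyloxy)-3,6-dimethoxybenzene) | COC1=C(OCc2ccccc2)C(OCc2ccccc2)=C(OC)C#C1 | intermediate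
19 | cesium 3,4-bis(benzyloxy)-2,5-dimethoxy-6-{3-[4-methoxy-2,5-bis(methoxymethoxy)phenyl]prop-2-ynoyl}phenoxide | [Cs+].[O-]c1c(OC)c(OCc2ccccc2)c(OCc2ccccc2)c(OC)c1C(=O)C#Cc1cc(OCOC)c(OC)cc1OCOC | intermediate
20 | 6,7-bis(benzyloxy)-5,8-dimethoxy-2-[4-methoxy-2,5-bis(methoxymethoxy)phenyl]-4H-chromen-4-one | COCOc1cc(OC)c(OCOC)cc1-c1cc(=O)c2c(OC)c(OCc3ccccc3)c(OCc3ccccc3)c(OC)c2o1 | intermediate
21 | 6,7-dihydroxy-5,8-dimethoxy-2-[4-methoxy-2,5-bis(methoxymethoxy)phenyl]-4H-chromen-4-one | COCOc1cc(OC)c(OCOC)cc1-c1cc(=O)c2c(OC)c(O)c(O)c(OC)c2o1 | intermediate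
22 | 7-(benzyloxy)-6-hydroxy-5,8-dimethoxy-2-[4-methoxy-2,5-bis(methoxymethoxy)phenyl]-4H-chromen-4-one | COCOc1cc(OC)c(OCOC)cc1-c1cc(=O)c2c(OC)c(O)c(OCc3ccccc3)c(OC)c2o1 | intermediate
23 | 7-(benzyloxy)-5,6,8-trimethoxy-2-[4-methoxy-2,5-bis(methoxymethoxy)phenyl]-4H-chromen-4-one | COCOc1cc(OC)c(OCOC)cc1-c1cc(=O)c2c(OC)c(OC)c(OCc3ccccc3)c(OC)c2o1 | intermediate
24 | 2-(2,5-dihydroxy-4-methoxyphenyl)-5,7-dihydroxy-6,8-dimethoxy-4H-chromen-4-one | COc1cc(O)c(-c2cc(=O)c3c(O)c(OC)c(O)c(OC)c3o2)cc1O | target

## Step count and risks

Total: 14 steps. Longest linear sequence: 11 steps (1 to 12 in six steps, then steps 10 to 14). The second branch, 13 to 17, is three steps.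

**Step 10 (key step).** Three processes can divert material: protonation of the aryl anion before acyl transfer, so that only O-arylation takes place; thermal loss of CO2 from the cesium propiolate at 125 °C; and partial 5-exo closure of 19, whose ketone is twisted out of conjugation by the flanking 5-OMe and phenoxide. Fallback from 15 and 12, returning at 20: a Heck reaction of 15 with acrylic acid (Pd(OAc)2, P(o-tol)3, Et3N, DMF, 90 °C) would give (E)-3-[4-methoxy-2,5-bis(methoxymethoxy)phenyl]prop-2-enoic acid F1. This acid does not decarboxylate, so the CsF-triggered insertion of the aryne from 12 can be driven to complete acyl transfer. It would pass through (E)-1-[3,4-bis(benzyloxy)-6-hydroxy-2,5-dimethoxyphenyl]-3-[4-methoxy-2,5-bis(methoxymethoxy)phenyl]prop-2-en-1-one F2, formed as its phenoxide and not isolated. F2 can only close 6-endo-trig, leading to racemic 6,7-bis(benzyloxy)-5,8-dimethoxy-2-[4-methoxy-2,5-bis(methoxymethoxy)phenyl]chroman-4-one F3. Dehydrogenation of F3 with DDQ in dioxane at reflux would then give 20.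

**Step 5.** Bromine scrambling between 6 and unreacted 5, or loss of LiBr from 6 to an aryne, could compete with borylation. Fallback from 5, returning at 8: bromine–lithium exchange on 5 (n-BuLi, THF, −78 °C), B(OMe)3 and H2O2/NaOH would give 3,4-bis(benzyloxy)-2,5-dimethoxyphenol F4. The single free ring position of F4, ortho to the hydroxyl, would then be brominated with NBS in MeCN at −20 °C to give 8. This costs one more step and avoids any ortho-bromoaryllithium.

**Step 9.** Slow oxidative addition to the electron-rich, ortho-substituted iodide could let decarboxylation of the product and a second coupling to a diarylalkyne take over. Fallback from 15, returning at 17: Sonogashira coupling with trimethylsilylacetylene (PdCl2(PPh3)2, CuI, Et3N) would give {[4-methoxy-2,5-bis(methoxymethoxy)phenyl]ethynyl}trimethylsilane F5. K2CO3 in MeOH would give 1-ethynyl-4-methoxy-2,5-bis(methoxymethoxy)benzene F6, and deprotonation of F6 with n-BuLi at −78 °C followed by CO2 would give 17.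

**Step 12.** Proton exchange between the two phenoxides could cause loss of site selectivity and double benzylation, and the diol could be oxidised by air under base. Fallback from 21, returning at 22: Mitsunobu benzylation (benzyl alcohol, PPh3, diisopropyl azodicarboxylate, THF, 0 °C). Here no free dianion is present and the more acidic 7-OH is the one that protonates the betaine and is alkylated. No compound outside the main list is made, so this fallback is entered as F0.

**Step 14.** Over-demethylation at the 6-OMe next to the boron chelate, C-benzylation of the electron-rich ring B, or oxidation of the liberated hydroquinone during work-up could occur. Fallback from 23, returning at 24, removing one kind of group at a time: hydrogenolysis (H2, 10% Pd/C, EtOAc–MeOH) would give 7-hydroxy-5,6,8-trimethoxy-2-[4-methoxy-2,5-bis(methoxymethoxy)phenyl]-4H-chromen-4-one F7. HCl in MeOH at rt would then remove the acetals to give 2-(2,5-dihydroxy-4-methoxyphenyl)-7-hydroxy-5,6,8-trimethoxy-4H-chromen-4-one F8. AlCl3 in MeCN at rt, the classical peri-selective demethylation of 5-methoxyflavones, would finally convert F8 into 24.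

Further compounds
F1 | step 10 | (E)-3-[4-methoxy-2,5-bis(methoxymethoxy)phenyl]prop-2-enoic acid | OC(=O)/C=C/c1cc(OCOC)c(OC)cc1OCOC
F2 | step 10 | (E)-1-[3,4-bis(benzyloxy)-6-hydroxy-2,5-dimethoxyphenyl]-3-[4-methoxy-2,5-bis(methoxymethoxy)phenyl]prop-2-en-1-one | COCOc1cc(OC)c(OCOC)cc1/C=C/C(=O)c1c(O)c(OC)c(OCc2ccccc2)c(OCc2ccccc2)c1OC
F3 | step 10 | 6,7-bis(benzyloxy)-5,8-dimethoxy-2-[4-methoxy-2,5-bis(methoxymethoxy)phenyl]chroman-4-one (racemic) | COCOc1cc(OC)c(OCOC)cc1C1CC(=O)c2c(OC)c(OCc3ccccc3)c(OCc3ccccc3)c(OC)c2O1
F4 | step 5 | 3,4-bis(benzyloxy)-2,5-dimethoxyphenol | COc1cc(O)c(OC)c(OCc2ccccc2)c1OCc1ccccc1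
F5 | step 9 | {[4-methoxy-2,5-bis(methoxymethoxy)phenyl]ethynyl}trimethylsilane | COCOc1cc(OC)c(OCOC)cc1C#C[Si](C)(C)C
F6 | step 9 | 1-ethynyl-4-methoxy-2,5-bis(methoxymethoxy)benzene | COCOc1cc(OC)c(OCOC)cc1C#C
F0 | step 12 | none | none
F7 | step 14 | 7-hydroxy-5,6,8-trimethoxy-2-[4-methoxy-2,5-bis(methoxymethoxy)phenyl]-4H-chromen-4-one | COCOc1cc(OC)c(OCOC)cc1-c1cc(=O)c2c(OC)c(OC)c(O)c(OC)c2o1
F8 | step 14 | 2-(2,5-dihydroxy-4-methoxyphenyl)-7-hydroxy-5,6,8-trimethoxy-4H-chromen-4-one | COc1cc(O)c(-c2cc(=O)c3c(OC)c(OC)c(O)c(OC)c3o2)cc1O
A1 | alternative 1 | 1,3-dimethoxyacetone | COCC(=O)COC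
A2 | alternative 1 | dimethyl malonate | COC(=O)CC(=O)OC
A3 | alternative 1 | 2,4-dimethoxybenzene-1,3,5-triol | COc1c(O)cc(O)c(OC)c1O
A4 | alternative 2 | 6-{4-[2,5-bis(benzyloxy)-4-methoxyphenyl]-2-oxobut-3-yn-1-yl}-4-hydroxy-3,5-dimethoxy-2H-pyran-2-one | COc1c(O)c(OC)c(CC(=O)C#Cc2cc(OCc3ccccc3)c(OC)cc2OCc2ccccc2)oc1=O
A5 | alternative 2 | 2-[2,5-bis(benzyloxy)-4-methoxyphenyl]-5,7-dihydroxy-6,8-dimethoxychromen-4-one | COc1cc(OCc2ccccc2)c(-c2cc(=O)c3c(O)c(OC)c(O)c(OC)c3o2)cc1OCc1ccccc1
A6 | alternative 3 | 4-methoxy-2-(trimethylsilyloxy)furan | COc1cc(O[Si](C)(C)C)oc1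
A7 | alternative 3 | 5,7-bis(benzyloxy)-2-ethynyl-6,8-dimethoxychromen-4-one | C#Cc1cc(=O)c2c(OCc3ccccc3)c(OC)c(OCc3ccccc3)c(OC)c2o1
A8 | alternative 3 | 5,7-bis(benzyloxy)-2-(2,5-dihydroxy-4-methoxyphenyl)-6,8-dimethoxychromen-4-one | COc1cc(O)c(-c2cc(=O)c3c(OCc4ccccc4)c(OC)c(OCc4ccccc4)c(OC)c3o2)cc1O
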